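At the reading, 3.0 d after the start, the length asked for is monomer in chains divided by the number of chains, in two flasks that differ in protic impurity.

- Saturday's: free monomer 0.20 M; protic impurity 0.200 M; initiator 0.70 mM; time 3.0 d
- Friday's: free monomer 0.20 M; protic impurity 0.0600 M; initiator 0.70 mM; time 3.0 d

- which of the two ends with the longer chains by the average number of monomer units in a chain (living and dead chains, two that joined counted as one) ("neither" if they lie within 10%) (Saturday's / Friday's / neither)
- average number of monomer units in a chain (living and dead chains, two that joined counted as one) at the end, Saturday's
- average number of monomer units in a chain (living and dead chains, two that joined counted as one) at the end, Friday's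

    initiator → 2 initiating radical (k1 = 0.00155 h⁻¹)
    free monomer + growing radical → monomer in chains + growing radical, rate k2*[growing radical]*[free monomer] (k2 = 7.51 × 10⁶ M⁻¹ h⁻¹)
    protic impurity + free monomer → quenched substrate (k3 = 0.354 M⁻¹ h⁻¹)
    free monomer + initiating radical → growing radical + monomer in chains (k4 = 1.38 × 10⁵ M⁻¹ s⁻¹)
    2 growing radical → dead chain (k5 = 1.8 × 10⁷ M⁻¹ s⁻¹)

Each initiator lost gives two radicals and two radicals make one chain, so I count chains as initiator lost: 7.39 × 10⁻⁵ M in either flask. I replace the initiator curve by its mean and let radicals pair as fast as they form, which gives c(growing radical) = 3.98 × 10⁻⁹ M, a value the start exceeds by 2.75%. That balance holds because the first half-life of this radical, 6.98 s, is far shorter than the run.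

Growth and quenching both run in proportion to c(free monomer), so dividing the two rates cancels it. What remains is the exchange concentration, the growth constant times c(growing radical) over the quench constant, which is the monomer in chains gained per unit of ln c(protic impurity) lost: 0.0845 M. This is a selectivity factor in concentration units.

I try 40.0% of the protic impurity left in Saturday's. Chains then gain 0.0774 M and the impurity takes 0.120 M, which leaves 0.002586 M of free monomer. Decay at the mean loss constant, with half the charged impurity, leaves 0.001815 M, close enough. The length is 1050.

For Friday's I try 20.0% left. Chains gain 0.136 M, the balance leaves 0.0160 M of free monomer, and the same decay leaves 0.0108 M, a rougher fit. The length is 1840, so Friday's comes out longer.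

The forecast says Friday's, with 1062 (1030 to 1095) for Saturday's and 1874 (1820 to 1930) for Friday's, on the ground that “the number of chains equals the initiator consumed”. Its two lengths stand a little above mine .

The simulation gives Friday's, with 1060 for Saturday's and 1870 for Friday's.

Dead chain stands at 7.39 × 10⁻⁵ M in Saturday's and 7.39 × 10⁻⁵ M in Friday's, while monomer in chains stands at 39.2% and 69.2% of the free monomer charged. The cheap route is the exchange concentration times a logarithm, divided by the chain count. Saturday's neighbour holds 0.50 M of free monomer and ends with 3.8% of its protic impurity. The same 0.0845 M gives 0.277 M in chains, and over 7.39 × 10⁻⁵ M chains a length of 3750. That flask gives 3790.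

All constants were chosen freely.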